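The earlier runs and the new flask are calculated with made-up constants; the scatter is artificial.

Z is slow to appear: the ochre run shows 0.7% of Z at 4.00 min beside 12.6% of E, and each reading scatters by 1 percentage point.

- ochre: Q 0.75 M; run made earlier
- flask: Q 1.5 M; time 40 min
ochre run (percent of the Q charged)

| time / min | Z / % | E / % |
|---|---|---|
| 0.333 | 0 | 1.6 |
| 0.500 | 0.1 | 3.9 |
| 0.833 | 0 | 4.0 |
| 1.33 | 0.2 | 7.9 |
| 2.50 | 0.7 | 9.9 |
| 4.00 | 0.7 | 12.6 |

(each reading ± 1 percentage point)

- share of Z in Z plus E at 15 s
- share of Z in Z plus E at 3.0 min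
- share of Z in Z plus E at 40 min
- which of Z and E there is more of at 40 min

The chair opened with the balance of Q, the one charge and so the limiting reagent: c_Q, c_E, c_Z and whatever goes unread add up to the charge. In the ochre run at 4.00 min, E and Z hold 13.3%, so the remaining 86.7% stands as Q or as something unread.

The kineticist replied that one ratio, c_Z/c_E, sidesteps that unknown remainder if Z comes from E by a first-order step. She expected it to climb with time, and assumed the same slope at both charges. From the two latest ochre readings she took 0.0186 min⁻¹, and named this slope of c_Z/c_E against time the pace of Z. The same sum gives it a scatter of 0.0188 min⁻¹, about as large as the pace itself, so the readings barely tell it from zero. Her reckoning for the flask at 40 min was a share of 42.7%, and one scatter up gave 59.9%.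

The forecast, reached separately, put the shares at 1%, 6% and 45%, with E ahead at 40 min, and argued: “That looks like a consecutive route, E → Z, rather than a parallel one.”

The flask gives 0.156% at 15 s, 1.72% at 3.0 min and 17.3% at 40 min, with E ahead, 17.6% against 3.68%.

    Q ⇌ E (K = 1.20, k = 7.90 × 10⁻⁴ s⁻¹)
    E ⇌ Z (K = 0.670, k = 2.10 × 10⁻⁴ s⁻¹)
    Z ⇌ G (K = 1.30, k = 0.00290 s⁻¹)
    2 Q → X (k = 7.20 × 10⁻⁴ L mol⁻¹ s⁻¹)

Taken as c_Z/c_E divided by the time, the flask's own mean pace up to 40 min is 0.005220 min⁻¹. That is 0.0134 min⁻¹ below the pace read from the ochre run, a gap smaller than the scatter of that reading. Carried unchanged to the neighbouring flask, charged with 0.90 M of Q instead of 1.5 M, this pace gives a share of 17.3% at 40 min. The neighbouring flask gives 16.6%, with 22.5% of E against 4.46% of Z.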